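Cuts: N–CH3 first, then C4a–C5 and C8–C8a of ring A. Ring C is cut at C2–C3 and O1–C8a, and the diene at its acetyl bond (C6–C7).
Enabling feature: ring A (C4a, C5, C6, C7, C8, C8a) is a phloroglucinol. Its C8a oxygen is O1 of ring C and its C4a carries the C4 ketone, so C4a=C8a is the push–pull alkene of a dihydropyranone. C5–C6–C7–C8 has the oxygen pattern of an acetoacetate bis(enol ether) with the piperidine on its inner carbon, so partner polarity decides 6- against 8-substitution.
Forward order: ring C is built on the ring B aldehyde and armed with a sulfinyl group at the future C4a. The purchased piperidine acid becomes the diene. Ring A closes last by [4+2] cycloaddition, sulfoxide elimination and aromatisation, followed by Boc removal and N-methylation.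
Stereochemistry: piperidine C2 (R) comes with the chiral-pool acid, and flavanone C2 (S) comes from the (S)-BINOL/Ti(OiPr)4-catalysed hetero-Diels–Alder step. All later steps are neutral or mildly acidic, so ring C stays closed and the benzylic C–N bond does not ionise.

Key step: step 8

Assumption: the (S)-BINOL/Ti(OiPr)4 catalyst is taken to open the aldehyde face that leads to the (S)-pyranone, the same facial sense it shows in allylations and aldol additions of aromatic aldehydes.

Step 1
Reactants: 1 (2R)-2-[1-(tert-butoxycarbonyl)piperidin-2-yl]acetic acid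
Product: 2 methyl 2-[(2R)-1-(tert-butoxycarbonyl)piperidin-2-yl]acetate
Conditions: MeI, K2CO3, DMF, rt
Reagents that add atoms: iodomethane, CI
Why: SN2 O-alkylation of the carboxylate under mild base, which leaves the carbamate and the non-acidic ring stereocentre untouched.

Step 2
Reactants: 2 methyl 2-[(2R)-1-(tert-butoxycarbonyl)piperidin-2-yl]acetate; 3 N-methoxy-N-methylacetamide
Product: 6 methyl 2-[(2R)-1-(tert-butoxycarbonyl)piperidin-2-yl]-3-oxobutanoate (both α-epimers), via lithium enolate 4 (not isolated), via tetrahedral lithium adduct 5 (not isolated)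
Conditions: LiN(iPr)2 (1.1 equiv), THF, −78 °C; 3, −78 → −40 °C; AcOH
Reagents that add atoms: none
Why: Crossed Claisen-type C-acylation of an ester enolate with an N-methoxy-N-methylamide, in which the chelated adduct 5 persists until the quench so that one equivalent of base suffices and no O- or double acylation occurs, the low temperature holds back β-elimination of the carbamate, and the new α-centre is unimportant because step 3 makes it sp2.

Step 3
Reactants: 6 methyl 2-[(2R)-1-(tert-butoxycarbonyl)piperidin-2-yl]-3-oxobutanoate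
Product: 7 methyl 2-[(2R)-1-(tert-butoxycarbonyl)piperidin-2-yl]-3-(trimethylsilyloxy)but-2-enoate (alkene geometry immaterial)
Conditions: Me3SiCl, Et3N, toluene, rt; filtration under argon
Reagents that add atoms: chlorotrimethylsilane, C[Si](C)(C)Cl
Why: Soft enolisation and O-silylation of a β-keto ester, the usual first stage towards 1,3-bis(silyloxy)dienes, under an amine base too weak to drive retro-Michael loss of the carbamate nitrogen from the stabilised enolate.

Step 4
Reactants: 7 methyl 2-[(2R)-1-(tert-butoxycarbonyl)piperidin-2-yl]-3-(trimethylsilyloxy)but-2-enoate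
Product: 9 tert-butyl (2R)-2-[1-methoxy-1,3-bis(trimethylsilyloxy)buta-1,3-dien-2-yl]piperidine-1-carboxylate (ketene acetal geometry immaterial), via lithium dienolate 8 (not isolated)
Conditions: LiN(iPr)2, THF, −78 °C; Me3SiCl, −78 → 0 °C; pentane, filtration, used crude
Reagents that add atoms: chlorotrimethylsilane, C[Si](C)(C)Cl
Why: Kinetic γ-deprotonation of the β-silyloxy enoate at its methyl group and O-silylation of the extended enolate (silyl ketene acetal formation), the piperidine C2–H being on the α-substituent and therefore not vinylogously acidified.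

Step 5
Reactants: 10 4-(tert-butyldimethylsilyloxy)benzaldehyde; 11 (E)-1-methoxy-3-(trimethylsilyloxy)buta-1,3-diene
Product: 13 (2S)-2-[4-(tert-butyldimethylsilyloxy)phenyl]-2,3-dihydro-4H-pyran-4-one, via silyl aldol adduct 12 (not isolated)
Conditions: (S)-BINOL (20 mol %), Ti(OiPr)4 (10 mol %), 4 Å MS, Et2O, −20 °C; then TFA, CH2Cl2, 0 °C
Reagents that add atoms: none
Why: Catalytic enantioselective hetero-Diels–Alder reaction in its Mukaiyama aldol/cyclisation mode, in which the BINOLate–titanium complex binds the aldehyde and leaves one face open to the diene terminus, setting C2 as S in 12, and TFA then closes ring C by oxa-Michael addition and loss of methanol without touching that centre or the aryl silyl ether.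

Step 6
Reactants: 13 (2S)-2-[4-(tert-butyldimethylsilyloxy)phenyl]-2,3-dihydro-4H-pyran-4-one
Product: 15 (2S)-2-[4-(tert-butyldimethylsilyloxy)phenyl]-5-(phenylsulfanyl)-2,3-dihydro-4H-pyran-4-one, via chloro sulfide adduct 14 (not isolated)
Conditions: PhSH, N-chlorosuccinimide, CH2Cl2, 0 °C (forms PhSCl); 13, −78 °C; Et3N, −78 → 0 °C
Reagents that add atoms: thiophenol, Sc1ccccc1
Why: Electrophilic sulfenylation of a vinylogous ester by addition–elimination, in which the sulfenyl chloride attacks the nucleophilic α-carbon C5, chloride caps the oxocarbenium carbon C6, and Et3N removes the doubly activated H-5 to expel chloride and restore the C5=C6 alkene.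

Step 7
Reactants: 15 (2S)-2-[4-(tert-butyldimethylsilyloxy)phenyl]-5-(phenylsulfanyl)-2,3-dihydro-4H-pyran-4-one
Product: 16 (2S)-2-[4-(tert-butyldimethylsilyloxy)phenyl]-5-(phenylsulfinyl)-2,3-dihydro-4H-pyran-4-one (both sulfur epimers)
Conditions: mCPBA (1.0 equiv), CH2Cl2, −78 → −20 °C
Reagents that add atoms: 3-chloroperoxybenzoic acid, O=C(OO)c1cccc(Cl)c1
Why: Chemoselective sulfide-to-sulfoxide oxidation with one equivalent of peracid in the cold, the push–pull alkene being too electron-poor for epoxidation and the configuration at sulfur irrelevant because sulfur leaves in step 8.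

Step 8
Reactants: 9 tert-butyl (2R)-2-[1-methoxy-1,3-bis(trimethylsilyloxy)buta-1,3-dien-2-yl]piperidine-1-carboxylate; 16 (2S)-2-[4-(tert-butyldimethylsilyloxy)phenyl]-5-(phenylsulfinyl)-2,3-dihydro-4H-pyran-4-one
Product: 19 tert-butyl (2R)-2-[(2S)-5,7-dihydroxy-2-(4-hydroxyphenyl)-4-oxo-3,4-dihydro-2H-chromen-6-yl]piperidine-1-carboxylate, via cycloadduct 17 (not isolated), via cyclohexadiene ketal 18 (not isolated)
Conditions: 9 (1.5 equiv), N,O-bis(trimethylsilyl)acetamide (BSA, 2.5 equiv), toluene (1 M), rt → 70 °C; then KHF2, MeOH, rt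
Reagents that add atoms: none
Why: Proposed new method: a normal-electron-demand, strongly asynchronous [4+2] cycloaddition is expected in which the terminal CH2 of 9 (largest HOMO coefficient) bonds to C6 of 16 (largest LUMO coefficient, β to both the ketone and the sulfinyl group) to make C8–C8a, and the ketene acetal carbon then bonds to C5 of 16 to make C4a–C5. Ring A thus closes as a six-membered carbocycle by intermolecular cycloaddition or, if the path is stepwise, by 6-(enolexo)-exo-trig attack of the sulfinyl-stabilised enolate carbon on the ester-derived oxocarbenium ion, which leads to the same adduct 17. The selectivity needed is regiochemical (piperidine at C6, not C8), and it is secured by the matched polarisation of the partners, by the blocked α-carbon of the diene and by O1 being bonded to C8a from the start. Suprafacial addition places the sulfinyl group on C4a and H-8a cis, so 17 should lose benzenesulfenic acid by thermal syn elimination under neutral conditions and O1 becomes vinylic in 18 before it can be expelled from C8a; loss of methanol from the C5 ketal then aromatises the ring, BSA keeps the sulfenic acid and methanol from protonating unreacted 9, and mildly acidic KHF2 cleaves the two trimethylsilyl ethers and the aryl TBS ether. No new stereocentre survives, since C4a, C5 and C8a all end as sp2 carbons, so facial and endo/exo selectivity do not matter, and C2 and piperidine C2 are spectators in a medium free of base and strong acid. The closest known reaction type is the Diels–Alder/elimination benzannulation of 1-alkoxy-1,3-bis(silyloxy)dienes with sulfinyl- or halogen-substituted quinones, together with cycloadditions of 3-acceptor-substituted chromones; a monocyclic 5-sulfinyl-2,3-dihydropyran-4-one has not been shown to react in this way.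

Step 9
Reactants: 19 tert-butyl (2R)-2-[(2S)-5,7-dihydroxy-2-(4-hydroxyphenyl)-4-oxo-3,4-dihydro-2H-chromen-6-yl]piperidine-1-carboxylate
Product: 20 (2S)-5,7-dihydroxy-2-(4-hydroxyphenyl)-6-[(2R)-piperidin-2-yl]-2,3-dihydro-4H-chromen-4-one hydrochloride
Conditions: HCl (4 M in 1,4-dioxane), CH2Cl2, 0 °C → rt; evaporation, trituration with Et2O
Reagents that add atoms: hydrogen chloride, Cl
Why: Acidolysis of the tert-butyl carbamate (loss of the tert-butyl cation, then decarboxylation) is much faster than ionisation of the benzylic C–N bond, the ammonium ion formed is a poor leaving group, and cold anhydrous acid does not open ring C, so both stereocentres should hold.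

Step 10
Reactants: 20 (2S)-5,7-dihydroxy-2-(4-hydroxyphenyl)-6-[(2R)-piperidin-2-yl]-2,3-dihydro-4H-chromen-4-one hydrochloride
Product: 22 (2S)-5,7-dihydroxy-2-(4-hydroxyphenyl)-6-[(2R)-1-methylpiperidin-2-yl]-2,3-dihydro-4H-chromen-4-one (target), via benzoxazine 21 (not isolated)
Conditions: aq. HCHO (1.1 equiv), NaOAc, NaBH(OAc)3, MeCN–THF, 0 °C → rt; pH 7 phosphate work-up
Reagents that add atoms: formaldehyde, C=O
Why: Reductive amination in which the N-methylene iminium ion is parked reversibly on O-7 as the 1,3-benzoxazine 21 and reduced from its open form, NaBH(OAc)3 leaving the hydrogen-bonded aryl ketone alone, the acetate buffer keeping ring C closed, and the near-stoichiometric formaldehyde sparing the nucleophilic C8.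

Compound list
1 | (2R)-2-[1-(tert-butoxycarbonyl)piperidin-2-yl]acetic acid | CC(C)(C)OC(=O)N1CCCC[C@@H]1CC(=O)O | starting material
2 | methyl 2-[(2R)-1-(tert-butoxycarbonyl)piperidin-2-yl]acetate | CC(C)(C)OC(=O)N1CCCC[C@@H]1CC(=O)OC | intermediate
3 | N-methoxy-N-methylacetamide | CC(=O)N(C)OC | starting material
4 | lithium enolate of 2 | CC(C)(C)OC(=O)N1CCCC[C@@H]1C=C(OC)[O-].[Li+] | intermediate
5 | lithium alkoxide adduct of 4 and 3 (tetrahedral) | CC(C)(C)OC(=O)N1CCCC[C@@H]1C(C(=O)OC)C(C)([O-])N(C)OC.[Li+] | intermediate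
6 | methyl 2-[(2R)-1-(tert-butoxycarbonyl)piperidin-2-yl]-3-oxobutanoate (α-epimers) | CC(C)(C)OC(=O)N1CCCC[C@@H]1C(C(C)=O)C(=O)OC | intermediate
7 | methyl 2-[(2R)-1-(tert-butoxycarbonyl)piperidin-2-yl]-3-(trimethylsilyloxy)but-2-enoate | CC(C)(C)OC(=O)N1CCCC[C@@H]1C(C(=O)OC)=C(C)O[Si](C)(C)C | intermediate
8 | lithium dienolate of 7 | CC(C)(C)OC(=O)N1CCCC[C@@H]1C(C(=C)O[Si](C)(C)C)=C(OC)[O-].[Li+] | intermediate
9 | tert-butyl (2R)-2-[1-methoxy-1,3-bis(trimethylsilyloxy)buta-1,3-dien-2-yl]piperidine-1-carboxylate | C=C(O[Si](C)(C)C)C(=C(OC)O[Si](C)(C)C)[C@H]1CCCCN1C(=O)OC(C)(C)C | intermediate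
10 | 4-(tert-butyldimethylsilyloxy)benzaldehyde | O=Cc1ccc(O[Si](C)(C)C(C)(C)C)cc1 | starting material
11 | (E)-1-methoxy-3-(trimethylsilyloxy)buta-1,3-diene | CO/C=C/C(=C)O[Si](C)(C)C | starting material
12 | (1E,5S)-5-[4-(tert-butyldimethylsilyloxy)phenyl]-1-methoxy-5-(trimethylsilyloxy)pent-1-en-3-one | CO/C=C/C(=O)C[C@@H](c1ccc(O[Si](C)(C)C(C)(C)C)cc1)O[Si](C)(C)C | intermediate
13 | (2S)-2-[4-(tert-butyldimethylsilyloxy)phenyl]-2,3-dihydro-4H-pyran-4-one | O=C1C[C@@H](c2ccc(O[Si](C)(C)C(C)(C)C)cc2)OC=C1 | intermediate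
14 | (2S)-2-[4-(tert-butyldimethylsilyloxy)phenyl]-6-chloro-5-(phenylsulfanyl)tetrahydro-4H-pyran-4-one (C5, C6 undefined) | O=C1C[C@@H](c2ccc(O[Si](C)(C)C(C)(C)C)cc2)OC(Cl)C1Sc1ccccc1 | intermediate
15 | (2S)-2-[4-(tert-butyldimethylsilyloxy)phenyl]-5-(phenylsulfanyl)-2,3-dihydro-4H-pyran-4-one | O=C1C[C@@H](c2ccc(O[Si](C)(C)C(C)(C)C)cc2)OC=C1Sc1ccccc1 | intermediate
16 | (2S)-2-[4-(tert-butyldimethylsilyloxy)phenyl]-5-(phenylsulfinyl)-2,3-dihydro-4H-pyran-4-one (sulfur epimers) | O=C1C[C@@H](c2ccc(O[Si](C)(C)C(C)(C)C)cc2)OC=C1S(=O)c1ccccc1 | intermediate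
17 | tert-butyl (2R)-2-[(2S)-2-[4-(tert-butyldimethylsilyloxy)phenyl]-5-methoxy-4-oxo-4a-(phenylsulfinyl)-5,7-bis(trimethylsilyloxy)-3,4,4a,5,8,8a-hexahydro-2H-chromen-6-yl]piperidine-1-carboxylate (cis ring fusion, sulfinyl and H-8a cis, other transient centres undefined) | O=C1C[C@@H](c2ccc(O[Si](C)(C)C(C)(C)C)cc2)OC2CC(O[Si](C)(C)C)=C([C@H]3CCCCN3C(=O)OC(C)(C)C)C(OC)(O[Si](C)(C)C)C12S(=O)c1ccccc1 | intermediate
18 | tert-butyl (2R)-2-[(2S)-2-[4-(tert-butyldimethylsilyloxy)phenyl]-5-methoxy-4-oxo-5,7-bis(trimethylsilyloxy)-3,4,5,8-tetrahydro-2H-chromen-6-yl]piperidine-1-carboxylate (C5 undefined) | O=C1C[C@@H](c2ccc(O[Si](C)(C)C(C)(C)C)cc2)OC2=C1C(OC)(O[Si](C)(C)C)C([C@H]1CCCCN1C(=O)OC(C)(C)C)=C(O[Si](C)(C)C)C2 | intermediate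
19 | tert-butyl (2R)-2-[(2S)-5,7-dihydroxy-2-(4-hydroxyphenyl)-4-oxo-3,4-dihydro-2H-chromen-6-yl]piperidine-1-carboxylate | CC(C)(C)OC(=O)N1CCCC[C@@H]1c1c(O)cc2c(c1O)C(=O)C[C@@H](c1ccc(O)cc1)O2 | intermediate
20 | (2S)-5,7-dihydroxy-2-(4-hydroxyphenyl)-6-[(2R)-piperidin-2-yl]-2,3-dihydro-4H-chromen-4-one hydrochloride | N1CCCC[C@@H]1c1c(O)cc2c(c1O)C(=O)C[C@@H](c1ccc(O)cc1)O2.Cl | intermediate
21 | 1,3-benzoxazine in which one CH2 links the piperidine nitrogen to O-7 of the free amine of 20 (piperidine C2 R, flavanone C2 S) | C1CCCN2COc3cc4c(c(O)c3[C@@H]12)C(=O)C[C@@H](c1ccc(O)cc1)O4 | intermediate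
22 | (2S)-5,7-dihydroxy-2-(4-hydroxyphenyl)-6-[(2R)-1-methylpiperidin-2-yl]-2,3-dihydro-4H-chromen-4-one | CN1CCCC[C@@H]1c1c(O)cc2c(c1O)C(=O)C[C@@H](c1ccc(O)cc1)O2 | target

Total steps: 10. Longest linear sequence: 7 steps (steps 1–4 and 8–10). Steps 5–7 form the convergent branch.

Steps most likely to fail

Step 8. Three processes threaten the step.
- The second bond may fail to form because two fully substituted carbons must meet.
- The silyl ketene acetal may pass silicon to the sulfoxide oxygen and divert the dienophile into Pummerer-type chemistry.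
- O1 may be lost from C8a before the sulfoxide leaves.

The fallback runs the three events one at a time with known reactions. It sets out from sulfide 15 and diene 9 and comes back at 19. TMSOTf in CH2Cl2 at −78 °C converts 15 into its 4-silyloxy oxocarbenium ion. The terminal CH2 of 9 adds to C6 in a vinylogous Mukaiyama–Michael reaction, a reaction type established for chromones and dihydropyranones. This gives methyl 4-[(6S)-6-[4-(tert-butyldimethylsilyloxy)phenyl]-3-(phenylsulfanyl)-4-(trimethylsilyloxy)-5,6-dihydro-2H-pyran-2-yl]-2-[(2R)-1-(tert-butoxycarbonyl)piperidin-2-yl]-3-(trimethylsilyloxy)but-2-enoate F1. Aqueous work-up hydrolyses it to methyl 4-[(6S)-6-[4-(tert-butyldimethylsilyloxy)phenyl]-4-oxo-3-(phenylsulfanyl)tetrahydro-2H-pyran-2-yl]-2-[(2R)-1-(tert-butoxycarbonyl)piperidin-2-yl]-3-oxobutanoate F2. A Dieckmann condensation with LiN(SiMe3)2 (2.2 equiv, THF, −78 → 0 °C, short contact to protect C2) closes C4a–C5. The product is tert-butyl (2R)-2-[(2S)-2-[4-(tert-butyldimethylsilyloxy)phenyl]-4,5,7-trioxo-4a-(phenylsulfanyl)octahydro-2H-chromen-6-yl]piperidine-1-carboxylate F3. mCPBA at −78 °C gives the corresponding 4a-(phenylsulfinyl) trione F4. On warming, F4 undergoes sulfoxide syn elimination and tautomerises to the 4'-O-tert-butyldimethylsilyl ether of 19 F5. KHF2 in MeOH then gives 19.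

Step 3. Amine-mediated enolisation may be too slow for a β-keto ester whose α-carbon carries a branched, carbamate-flanked substituent. The strained tetrasubstituted silyl enol ether may also hydrolyse on handling, which would cut off the supply of 9. The fallback replaces the 3-silyloxy group by a chromatography-stable acetal enol ether. It sets out from 6 and comes back at 20. O-Alkylation of the sodium enolate of 6 (NaH, MOMCl, THF, 0 °C) gives methyl 2-[(2R)-1-(tert-butoxycarbonyl)piperidin-2-yl]-3-(methoxymethoxy)but-2-enoate F6. LiN(iPr)2 and then Me3SiCl convert F6 into tert-butyl (2R)-2-[1-methoxy-3-(methoxymethoxy)-1-(trimethylsilyloxy)buta-1,3-dien-2-yl]piperidine-1-carboxylate F7. Under the conditions of step 8, F7 and 16 pass through the 7-O-methoxymethyl analogue of 17 F8 and the 7-O-methoxymethyl analogue of 18 F9. The isolated product is tert-butyl (2R)-2-[(2S)-5-hydroxy-2-(4-hydroxyphenyl)-7-(methoxymethoxy)-4-oxo-3,4-dihydro-2H-chromen-6-yl]piperidine-1-carboxylate F10. HCl in dioxane–MeOH removes the carbamate and the acetal together and gives 20.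

Step 2. The hindered enolate may add too slowly to the amide. Proton transfer from the acetamide, or β-elimination of the carbamate on warming, could then take over. The fallback trades direct acylation for an aldol addition followed by oxidation. It sets out from 2 (through enolate 4) and comes back at 6. Acetaldehyde is added to 4 at −78 °C, and an AcOH quench gives methyl 2-[(2R)-1-(tert-butoxycarbonyl)piperidin-2-yl]-3-hydroxybutanoate F11 as a diastereomer mixture. Dess–Martin oxidation in CH2Cl2 converts F11 into 6.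

Further compounds
F1 | step 8 | methyl 4-[(6S)-6-[4-(tert-butyldimethylsilyloxy)phenyl]-3-(phenylsulfanyl)-4-(trimethylsilyloxy)-5,6-dihydro-2H-pyran-2-yl]-2-[(2R)-1-(tert-butoxycarbonyl)piperidin-2-yl]-3-(trimethylsilyloxy)but-2-enoate | COC(=O)C(=C(O[Si](C)(C)C)CC1O[C@H](c2ccc(O[Si](C)(C)C(C)(C)C)cc2)CC(O[Si](C)(C)C)=C1Sc1ccccc1)[C@H]1CCCCN1C(=O)OC(C)(C)C
F2 | step 8 | methyl 4-[(6S)-6-[4-(tert-butyldimethylsilyloxy)phenyl]-4-oxo-3-(phenylsulfanyl)tetrahydro-2H-pyran-2-yl]-2-[(2R)-1-(tert-butoxycarbonyl)piperidin-2-yl]-3-oxobutanoate | O=C1C[C@@H](c2ccc(O[Si](C)(C)C(C)(C)C)cc2)OC(CC(=O)C(C(=O)OC)[C@H]2CCCCN2C(=O)OC(C)(C)C)C1Sc1ccccc1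
F3 | step 8 | tert-butyl (2R)-2-[(2S)-2-[4-(tert-butyldimethylsilyloxy)phenyl]-4,5,7-trioxo-4a-(phenylsulfanyl)octahydro-2H-chromen-6-yl]piperidine-1-carboxylate | O=C1C[C@@H](c2ccc(O[Si](C)(C)C(C)(C)C)cc2)OC2CC(=O)C([C@H]3CCCCN3C(=O)OC(C)(C)C)C(=O)C12Sc1ccccc1
F4 | step 8 | 4a-(phenylsulfinyl) trione derived from F3 | O=C1C[C@@H](c2ccc(O[Si](C)(C)C(C)(C)C)cc2)OC2CC(=O)C([C@H]3CCCCN3C(=O)OC(C)(C)C)C(=O)C12S(=O)c1ccccc1
F5 | step 8 | 4'-O-tert-butyldimethylsilyl ether of 19 | CC(C)(C)OC(=O)N1CCCC[C@@H]1c1c(O)cc2c(c1O)C(=O)C[C@@H](c1ccc(O[Si](C)(C)C(C)(C)C)cc1)O2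
F6 | step 3 | methyl 2-[(2R)-1-(tert-butoxycarbonyl)piperidin-2-yl]-3-(methoxymethoxy)but-2-enoate | CC(C)(C)OC(=O)N1CCCC[C@@H]1C(C(=O)OC)=C(C)OCOC
F7 | step 3 | tert-butyl (2R)-2-[1-methoxy-3-(methoxymethoxy)-1-(trimethylsilyloxy)buta-1,3-dien-2-yl]piperidine-1-carboxylate | C=C(OCOC)C(=C(OC)O[Si](C)(C)C)[C@H]1CCCCN1C(=O)OC(C)(C)C
F8 | step 3 | 7-O-methoxymethyl analogue of 17 | O=C1C[C@@H](c2ccc(O[Si](C)(C)C(C)(C)C)cc2)OC2CC(OCOC)=C([C@H]3CCCCN3C(=O)OC(C)(C)C)C(OC)(O[Si](C)(C)C)C12S(=O)c1ccccc1
F9 | step 3 | 7-O-methoxymethyl analogue of 18 | O=C1C[C@@H](c2ccc(O[Si](C)(C)C(C)(C)C)cc2)OC2=C1C(OC)(O[Si](C)(C)C)C([C@H]1CCCCN1C(=O)OC(C)(C)C)=C(OCOC)C2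
F10 | step 3 | tert-butyl (2R)-2-[(2S)-5-hydroxy-2-(4-hydroxyphenyl)-7-(methoxymethoxy)-4-oxo-3,4-dihydro-2H-chromen-6-yl]piperidine-1-carboxylate | CC(C)(C)OC(=O)N1CCCC[C@@H]1c1c(OCOC)cc2c(c1O)C(=O)C[C@@H](c1ccc(O)cc1)O2
F11 | step 2 | methyl 2-[(2R)-1-(tert-butoxycarbonyl)piperidin-2-yl]-3-hydroxybutanoate | CC(C)(C)OC(=O)N1CCCC[C@@H]1C(C(C)O)C(=O)OC
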